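**Assumption:** carbanions open (S)-epichlorohydrin at the unsubstituted epoxide carbon (not at C–Cl), so its stereocentre is carried through unchanged; "6Z" below means C8 syn to C5, as drawn in the target SMILES.

## Retrosynthetic overview

1. Target 23 ⇒ Wittig at C11=C12: left C15 phosphonium salt 20 + C25 apo-aldehyde 22. Then 22 ⇒ Wittig at C11'=C12': right C15 phosphonium salt 12 + C10 dialdehyde 21.
2. 12 ⇐ enynediol 11 ⇐ alkynylation/Horner–Wittig elimination of β-keto phosphine oxide 8 with enynol 9, which places C5'=C6' regiospecifically.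
3. Key step: 8 ⇐ epoxy ester 4 + lithiated EtP(O)Ph2 in one pot. Epoxide opening, γ-lactonisation and C-acylation through a 7-oxabicyclo[2.2.1]heptane hemiketalate build the oxolane ring and the carbocycle in one operation; C3' comes from (S)-epichlorohydrin.
4. 20 ⇐ ketoisophorone 4-ketal + 9, then Meyer–Schuster shift (6-ylidene-8-one) and deketalisation.
5. Ring order: the right cyclohexene ring (with its transient oxa-bridge) is built in step 2; the left ring is carried in from ketoisophorone.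

## Route

Step 1
Reactants: 1 methyl 2-methylpropanoate; 2 (2S)-2-(chloromethyl)oxirane
Product: 4 methyl 2,2-dimethyl-3-[(2S)-oxiran-2-yl]propanoate, via chlorohydrin alkoxide 3 (not isolated)
Conditions: LDA, THF, −78 °C; then 2, −78 → 23 °C
Reagents that add atoms: none
Why: Ester-enolate alkylation by epoxide opening and 3-exo-tet re-closure (any chloromethyl lactone is returned to 3 by the LiOMe it releases); the C–O bond at the stereocentre is never broken, so (S)-2 gives (2S)-4.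

Step 2
Reactants: 4 methyl 2,2-dimethyl-3-[(2S)-oxiran-2-yl]propanoate; 5 ethyl(diphenyl)phosphine oxide
Product: 8 (4S)-2-(diphenylphosphoryl)-4-hydroxy-2,6,6-trimethylcyclohexan-1-one (both C2 epimers), via butyrolactone 6 (not isolated), via bicyclic hemiketalate 7 (not isolated)
Conditions: 5, LDA (1.05 equiv), THF, −78 °C; 4, −78 → 23 °C; then LDA (1.2 equiv), −78 → 23 °C; H2O
Reagents that add atoms: none
Why: Proposed new method: lithiated 5 opens the terminal epoxide carbon, the γ-alkoxide closes onto the hindered ester to give lactone 6 (first ring), and the re-lithiated α-phosphoryl carbon attacks the lactone carbonyl to give the 7-oxabicyclo[2.2.1]heptane hemiketalate 7 (carbocycle, second ring), which opens to 8 on quench; the closest known chemistry is the Warren acylation of lithiated phosphine oxides by esters and lactones, here made intramolecular, and the carbinol stereocentre comes unchanged from 4.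

Step 3
Reactants: 8 (4S)-2-(diphenylphosphoryl)-4-hydroxy-2,6,6-trimethylcyclohexan-1-one; 9 (2E)-3-methylpent-2-en-4-yn-1-ol
Product: 11 (1R)-4-[(3E)-5-hydroxy-3-methylpent-3-en-1-yn-1-yl]-3,5,5-trimethylcyclohex-3-en-1-ol, via adduct 10 (not isolated)
Conditions: 9 (3 equiv), n-BuLi (6 equiv), THF, −78 → 0 °C; 8, −78 → 0 °C; then KOt-Bu, 23 → 45 °C; H2O
Reagents that add atoms: none
Why: Acetylide 1,2-addition to the non-enolisable ketone anti to the bulky Ph2P(O) group gives the cis-β-oxido phosphine oxide 10, which after Li→K exchange undergoes Horner–Wittig syn-elimination of diphenylphosphinate, so the tetrasubstituted C=C can only form next to the alkyne; the carbinol centre is untouched.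

Step 4
Reactants: 11 (1R)-4-[(3E)-5-hydroxy-3-methylpent-3-en-1-yn-1-yl]-3,5,5-trimethylcyclohex-3-en-1-ol
Product: 12 [(2E)-5-[(4R)-4-hydroxy-2,6,6-trimethylcyclohex-1-en-1-yl]-3-methylpent-2-en-4-yn-1-yl]triphenylphosphonium bromide
Conditions: PPh3·HBr, MeOH, 23 °C
Reagents that add atoms: triphenylphosphine hydrobromide, Br.c1ccc(cc1)P(c1ccccc1)c1ccccc1
Why: Phosphonium salt formation at the primary allylic carbon via the protonated alcohol is selective over the secondary ring OH and keeps the 9'E geometry.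

Step 5
Reactants: 13 2,6,6-trimethylcyclohex-2-ene-1,4-dione; 14 ethane-1,2-diol
Product: 15 7,9,9-trimethyl-1,4-dioxaspiro[4.5]dec-6-en-8-one
Conditions: p-TsOH (cat.), benzene, reflux, Dean–Stark
Reagents that add atoms: none
Why: Acid-catalysed ketalisation takes only the unhindered C4 carbonyl, because C1 is flanked by CMe2 and C(Me)=.

Step 6
Reactants: 15 7,9,9-trimethyl-1,4-dioxaspiro[4.5]dec-6-en-8-one; 9 (2E)-3-methylpent-2-en-4-yn-1-ol
Product: 16 8-[(3E)-5-hydroxy-3-methylpent-3-en-1-yn-1-yl]-7,9,9-trimethyl-1,4-dioxaspiro[4.5]dec-6-en-8-ol (racemic)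
Conditions: 9 (1.3 equiv), n-BuLi (2.6 equiv), THF, −78 → 0 °C; 15, −78 → 23 °C; H2O
Reagents that add atoms: none
Why: Lithium acetylide 1,2-addition to the only free ketone; the new carbinol centre is racemic and is destroyed in step 7.

Step 7
Reactants: 16 8-[(3E)-5-hydroxy-3-methylpent-3-en-1-yn-1-yl]-7,9,9-trimethyl-1,4-dioxaspiro[4.5]dec-6-en-8-ol
Product: 18 (4Z)-4-[(3E)-5-hydroxy-3-methyl-2-oxopent-3-en-1-ylidene]-3,5,5-trimethylcyclohex-2-en-1-one, via ketal enone 17 (not isolated)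
Conditions: Ph3PAuNTf2 (2 mol %), MeOH (2 equiv), toluene, 50 °C; then 1 M HCl, acetone, 23 °C; 6Z separated on SiO2, 6E re-equilibrated (cat. I2, hν) and recycled
Reagents that add atoms: water, O
Why: Gold-catalysed Meyer–Schuster rearrangement (formal 1,3-OH shift; no Rupe pathway because there is no β-H) followed by ketal hydrolysis; the exocyclic C=C geometry is under thermodynamic control, so 6Z is secured by separation and recycling.

Step 8
Reactants: 18 (4Z)-4-[(3E)-5-hydroxy-3-methyl-2-oxopent-3-en-1-ylidene]-3,5,5-trimethylcyclohex-2-en-1-one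
Product: 20 [(2E)-3-methyl-4-oxo-5-[(1Z)-2,6,6-trimethyl-4-oxocyclohex-2-en-1-ylidene]pent-2-en-1-yl]triphenylphosphonium bromide, via allylic bromide 19 (not isolated)
Conditions: CBr4 (1.1 equiv), PPh3 (2.3 equiv), CH2Cl2, 0 → 23 °C
Reagents that add atoms: triphenylphosphine, c1ccc(cc1)P(c1ccccc1)c1ccccc1; carbon tetrabromide, BrC(Br)(Br)Br
Why: Appel bromination of the primary allylic alcohol and in-situ SN2 quaternisation of PPh3 by the reactive γ-bromo enone; the medium is acid-free, so phosphine does not add to the enones.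

Step 9
Reactants: 12 right C15 phosphonium bromide; 21 (2E,4E,6E)-2,7-dimethylocta-2,4,6-trienedial
Product: 22 (2E,4E,6E,8E,10E)-13-[(4R)-4-hydroxy-2,6,6-trimethylcyclohex-1-en-1-yl]-2,7,11-trimethyltrideca-2,4,6,8,10-pentaen-12-ynal
Conditions: 21 (3 equiv), NaOMe, MeOH/CH2Cl2, 0 → 23 °C; then heptane, 80 °C (brief); crystallise
Reagents that add atoms: none
Why: Wittig olefination of the semi-stabilised allylic ylide with excess symmetrical dialdehyde gives the mono-adduct, and the hindered 11'Z isomer is isomerised thermally to all-E.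

Step 10
Reactants: 20 left C15 phosphonium bromide; 22 C25 apo-aldehyde
Product: 23 target CNP0205386.1
Conditions: 1,2-epoxybutane, EtOH, 70 °C, dark, Ar; crystallise/HPLC
Reagents that add atoms: none
Why: Wittig olefination with the keto-stabilised vinylogous ylide under neutral, epoxide-buffered conditions reacts only with the aldehyde (ketones and the free OH are untouched) and is E-selective at C11=C12.

## Compound list

1 | methyl 2-methylpropanoate | COC(=O)C(C)C | starting material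
2 | (2S)-2-(chloromethyl)oxirane, (S)-epichlorohydrin | ClC[C@@H]1CO1 | starting material
3 | lithium alkoxide of methyl (4S)-5-chloro-4-hydroxy-2,2-dimethylpentanoate (drawn as the alcohol) | ClC[C@@H](O)CC(C)(C)C(=O)OC | intermediate (not isolated)
4 | methyl 2,2-dimethyl-3-[(2S)-oxiran-2-yl]propanoate | COC(=O)C(C)(C)C[C@H]1CO1 | intermediate
5 | ethyl(diphenyl)phosphine oxide | CCP(=O)(c1ccccc1)c1ccccc1 | starting material
6 | (5S)-5-[2-(diphenylphosphoryl)propyl]-3,3-dimethyloxolan-2-one (both epimers at the P-bearing carbon) | CC(C[C@@H]1CC(C)(C)C(=O)O1)P(=O)(c1ccccc1)c1ccccc1 | intermediate (not isolated)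
7 | lithium (1R,4S)-2-(diphenylphosphoryl)-2,6,6-trimethyl-7-oxabicyclo[2.2.1]heptan-1-olate (drawn as the hemiketal; C2 epimers) | O[C@]12O[C@H](CC1(C)P(=O)(c1ccccc1)c1ccccc1)CC2(C)C | intermediate (not isolated)
8 | (4S)-2-(diphenylphosphoryl)-4-hydroxy-2,6,6-trimethylcyclohexan-1-one (C2 epimers) | CC1(P(=O)(c2ccccc2)c2ccccc2)C[C@@H](O)CC(C)(C)C1=O | intermediate
9 | (2E)-3-methylpent-2-en-4-yn-1-ol | C#C/C(C)=C/CO | starting material
10 | (4S)-2-(diphenylphosphoryl)-1-[(3E)-5-hydroxy-3-methylpent-3-en-1-yn-1-yl]-2,6,6-trimethylcyclohexane-1,4-diol, as its Li/K alkoxide (O1 cis to P) | CC1(P(=O)(c2ccccc2)c2ccccc2)C[C@@H](O)CC(C)(C)C1(O)C#C/C(C)=C/CO | intermediate (not isolated)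
11 | (1R)-4-[(3E)-5-hydroxy-3-methylpent-3-en-1-yn-1-yl]-3,5,5-trimethylcyclohex-3-en-1-ol | OC/C=C(\C)C#CC1=C(C)C[C@@H](O)CC1(C)C | intermediate
12 | [(2E)-5-[(4R)-4-hydroxy-2,6,6-trimethylcyclohex-1-en-1-yl]-3-methylpent-2-en-4-yn-1-yl]triphenylphosphonium bromide | [Br-].c1ccc(cc1)[P+](c1ccccc1)(c1ccccc1)C/C=C(\C)C#CC1=C(C)C[C@@H](O)CC1(C)C | intermediate
13 | 2,6,6-trimethylcyclohex-2-ene-1,4-dione (ketoisophorone) | CC1=CC(=O)CC(C)(C)C1=O | starting material
14 | ethane-1,2-diol | OCCO | starting material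
15 | 7,9,9-trimethyl-1,4-dioxaspiro[4.5]dec-6-en-8-one | CC1=CC2(CC(C)(C)C1=O)OCCO2 | intermediate
16 | 8-[(3E)-5-hydroxy-3-methylpent-3-en-1-yn-1-yl]-7,9,9-trimethyl-1,4-dioxaspiro[4.5]dec-6-en-8-ol (racemic) | CC1=CC2(CC(C)(C)C1(O)C#C/C(C)=C/CO)OCCO2 | intermediate
17 | (3E)-5-hydroxy-3-methyl-1-[(8Z)-7,9,9-trimethyl-1,4-dioxaspiro[4.5]dec-6-en-8-ylidene]pent-3-en-2-one | CC1=CC2(CC(C)(C)/C1=C/C(=O)/C(C)=C/CO)OCCO2 | intermediate (not isolated)
18 | (4Z)-4-[(3E)-5-hydroxy-3-methyl-2-oxopent-3-en-1-ylidene]-3,5,5-trimethylcyclohex-2-en-1-one | CC1=CC(=O)CC(C)(C)/C1=C/C(=O)/C(C)=C/CO | intermediate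
19 | (4Z)-4-[(3E)-5-bromo-3-methyl-2-oxopent-3-en-1-ylidene]-3,5,5-trimethylcyclohex-2-en-1-one | CC1=CC(=O)CC(C)(C)/C1=C/C(=O)/C(C)=C/CBr | intermediate (not isolated)
20 | [(2E)-3-methyl-4-oxo-5-[(1Z)-2,6,6-trimethyl-4-oxocyclohex-2-en-1-ylidene]pent-2-en-1-yl]triphenylphosphonium bromide | [Br-].CC1=CC(=O)CC(C)(C)/C1=C/C(=O)/C(C)=C/C[P+](c1ccccc1)(c1ccccc1)c1ccccc1 | intermediate
21 | (2E,4E,6E)-2,7-dimethylocta-2,4,6-trienedial | O=C/C(C)=C/C=C/C=C(C)/C=O | starting material
22 | (2E,4E,6E,8E,10E)-13-[(4R)-4-hydroxy-2,6,6-trimethylcyclohex-1-en-1-yl]-2,7,11-trimethyltrideca-2,4,6,8,10-pentaen-12-ynal | O=C/C(C)=C/C=C/C=C(C)/C=C/C=C(\C)C#CC1=C(C)C[C@@H](O)CC1(C)C | intermediate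
23 | CNP0205386.1: 3-oxo-4-en-6(Z)-ylidene-8-oxo left end, all-E C9–C9' chain, 7',8'-yne, (3'R)-3'-hydroxy right end | CC1=CC(=O)CC(C)(C)/C1=C/C(=O)/C(C)=C/C=C/C(C)=C/C=C/C=C(C)/C=C/C=C(\C)C#CC1=C(C)C[C@@H](O)CC1(C)C | target

## Totals and risks

Total step count: 10. Longest linear sequence: 6 steps (1 → 2 → 3 → 4 → 9 → 10).

Steps most likely to fail, each with a fallback:

Step 2. The carbanion may attack the ester before the epoxide, or the cascade may stop at the lactone. The fallback closes the ring by olefination instead of acylation. It sets out from 4: lithiated 5 with BF3·OEt2 at −78 °C opens the epoxide, and work-up gives lactone 6, now isolated. Dilithiated 9 adds once to the lactone carbonyl to give the open hydroxy ynone (2E,9S)-11-(diphenylphosphoryl)-1,9-dihydroxy-3,7,7-trimethyldodec-2-en-4-yn-6-one F1. KHMDS then forms the α-phosphoryl carbanion, which adds to the ynone carbonyl and eliminates diphenylphosphinate (intramolecular Horner–Wittig ring closure). This gives 11 directly, so the route is rejoined at 11.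

Step 3. The ketone is doubly neopentylic, and the syn-elimination must form a tetrasubstituted alkene. The fallback makes the enyne by cross-coupling. It sets out from 4: the dianion of propanoic acid (LDA) runs the same opening/lactonisation/C-acylation sequence to the β-keto acid (5S)-5-hydroxy-1,3,3-trimethyl-2-oxocyclohexane-1-carboxylic acid F2. Warming with dilute acid decarboxylates it to (4R)-4-hydroxy-2,2,6-trimethylcyclohexan-1-one F3. TBSCl/imidazole gives (4R)-4-[(tert-butyldimethylsilyl)oxy]-2,2,6-trimethylcyclohexan-1-one F4. LDA then PhNTf2 gives (4R)-4-[(tert-butyldimethylsilyl)oxy]-2,6,6-trimethylcyclohex-1-en-1-yl trifluoromethanesulfonate F5; enolisation is possible only towards C6. Sonogashira coupling with 9 (Pd(PPh3)4, CuI, Et3N) gives (2E)-5-[(4R)-4-[(tert-butyldimethylsilyl)oxy]-2,6,6-trimethylcyclohex-1-en-1-yl]-3-methylpent-2-en-4-yn-1-ol F6, and TBAF brings the route back at 11.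

Step 10. The vinylogous keto-ylide may be sluggish towards the polyenal and can scramble the C9=C10 geometry. The fallback reverses the polarity of the last olefination. It sets out from 22 and uses 18. MnO2 oxidises 18 to (2E)-3-methyl-4-oxo-5-[(1Z)-2,6,6-trimethyl-4-oxocyclohex-2-en-1-ylidene]pent-2-enal F7. NaBH4 reduces 22 to (2E,4E,6E,8E,10E)-13-[(4R)-4-hydroxy-2,6,6-trimethylcyclohex-1-en-1-yl]-2,7,11-trimethyltrideca-2,4,6,8,10-pentaen-12-yn-1-ol F8. PPh3·HBr converts F8 into [(2E,4E,6E,8E,10E)-13-[(4R)-4-hydroxy-2,6,6-trimethylcyclohex-1-en-1-yl]-2,7,11-trimethyltrideca-2,4,6,8,10-pentaen-12-yn-1-yl]triphenylphosphonium bromide F9. Its non-carbonyl-conjugated ylide (NaOMe) reacts with the geometrically fixed aldehyde F7, and the route comes back at 23.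

## Further compounds

F1 | step 2 | (2E,9S)-11-(diphenylphosphoryl)-1,9-dihydroxy-3,7,7-trimethyldodec-2-en-4-yn-6-one | CC(C[C@@H](O)CC(C)(C)C(=O)C#C/C(C)=C/CO)P(=O)(c1ccccc1)c1ccccc1
F2 | step 3 | (5S)-5-hydroxy-1,3,3-trimethyl-2-oxocyclohexane-1-carboxylic acid | CC1(C(=O)O)C[C@@H](O)CC(C)(C)C1=O
F3 | step 3 | (4R)-4-hydroxy-2,2,6-trimethylcyclohexan-1-one | CC1C[C@@H](O)CC(C)(C)C1=O
F4 | step 3 | (4R)-4-[(tert-butyldimethylsilyl)oxy]-2,2,6-trimethylcyclohexan-1-one | CC1C[C@@H](O[Si](C)(C)C(C)(C)C)CC(C)(C)C1=O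
F5 | step 3 | (4R)-4-[(tert-butyldimethylsilyl)oxy]-2,6,6-trimethylcyclohex-1-en-1-yl trifluoromethanesulfonate | FC(F)(F)S(=O)(=O)OC1=C(C)C[C@@H](O[Si](C)(C)C(C)(C)C)CC1(C)C
F6 | step 3 | (2E)-5-[(4R)-4-[(tert-butyldimethylsilyl)oxy]-2,6,6-trimethylcyclohex-1-en-1-yl]-3-methylpent-2-en-4-yn-1-ol | OC/C=C(\C)C#CC1=C(C)C[C@@H](O[Si](C)(C)C(C)(C)C)CC1(C)C
F7 | step 10 | (2E)-3-methyl-4-oxo-5-[(1Z)-2,6,6-trimethyl-4-oxocyclohex-2-en-1-ylidene]pent-2-enal | CC1=CC(=O)CC(C)(C)/C1=C/C(=O)/C(C)=C/C=O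
F8 | step 10 | (2E,4E,6E,8E,10E)-13-[(4R)-4-hydroxy-2,6,6-trimethylcyclohex-1-en-1-yl]-2,7,11-trimethyltrideca-2,4,6,8,10-pentaen-12-yn-1-ol | OC/C(C)=C/C=C/C=C(C)/C=C/C=C(\C)C#CC1=C(C)C[C@@H](O)CC1(C)C
F9 | step 10 | [(2E,4E,6E,8E,10E)-13-[(4R)-4-hydroxy-2,6,6-trimethylcyclohex-1-en-1-yl]-2,7,11-trimethyltrideca-2,4,6,8,10-pentaen-12-yn-1-yl]triphenylphosphonium bromide | [Br-].c1ccc(cc1)[P+](c1ccccc1)(c1ccccc1)C/C(C)=C/C=C/C=C(C)/C=C/C=C(\C)C#CC1=C(C)C[C@@H](O)CC1(C)C
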